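Readings and results come from a simulation with constants of no real substance, and the scatter is random.

Decide whether the second leg of winter, cooled after 15 h, adds enough target to beat dawn.

- the flask that ends with the higher amount of target, in percent of the substrate charged, or "neither" when 2 percentage points or less lies between them (dawn / winter / neither)
- final target, as a percentage of the substrate charged, in dawn
- final target, as a percentage of the substrate charged, in winter

| flask | substrate | temperature | remark | time |
|---|---|---|---|---|
| grey | 1.4 M | 35 °C | run made earlier |  |
| red | 2.2 M | 55 °C | run made earlier |  |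
| dawn | 1.0 M |  | at 70 °C throughout | 15 h |
| winter | 1.0 M |  | at 70 °C until 15 h, from then on at 40 °C | 30 h |

- grey (time / h: target / %, substrate / %): 15.0: 0.3, 90.6; 30.0: 1.4, 78.9; 50.0: 0.2, 69.0; 60.0: 1.6, 64.2; 72.0: 1.3, 58.9; 96.0: 2.8, 50.5; 120: 4.7, 41.5
- red (time / h: target / %, substrate / %): 5.00: 3.8, 60.9; 10.0: 4.3, 35.9; 15.0: 6.5, 22.2; 20.0: 10.7, 11.9; 25.0: 14.0, 6.9; 30.0: 14.9, 5.9; 40.0: 19.3, 2.8

(scatter of a reading: 1 percentage point)

- what was read earlier has a scatter of 1 percentage point, one standard deviation

1. Read the substrate rate constants. Take ln[substrate] as falling linearly with time, which is first order: the last grey reading gives 0.00733 h⁻¹, and the red reading at 20.0 h gives 0.106 h⁻¹.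

2. Apply Arrhenius to these two readings: the activation energy reads 112 kJ mol⁻¹. Extrapolate to 70 °C: 0.645 h⁻¹, a half-life of 1.07 h.

3. Balance the red run at 40.0 h: substrate and target sum to 22.1%, so 77.9% stands in unread intermediates. Target therefore forms through an intermediate pool.

4. Define the equivalent time: the hours at 70 °C that do the work of given hours at another temperature. Divide the hours by the Arrhenius slowdown, here 43.7 for 40 °C, assuming that target formation shares the activation energy above. The 15.0 h at 40 °C in winter then equal 0.343 h at 70 °C.

5. Note the forecast: dawn 33%, winter 35%, answer neither, since “winter's extra 15 h adds only about 2 points”.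

6. Reckon the gain with the equivalent time. The substrate half-life is shorter than the dawn time, so take the mean rate of dawn, using the forecast's 33% over 15 h, as a ceiling on the later rate. Multiplied by the equivalent time, this gives 0.76 percentage points, less than the margin and less than the forecast's gain. The verdict stays neither.

Winter ends at 28.8% and dawn at 28.6%: neither.

    substrate → intermediate A (k = 0.00970 min⁻¹, Ea = 111 kJ mol⁻¹)
    intermediate A → target (k = 8.50 × 10⁻⁴ min⁻¹, Ea = 106 kJ mol⁻¹)
    intermediate A ⇌ intermediate B (K = 19.0, k = 0.00210 min⁻¹, Ea = 104 kJ mol⁻¹, ΔH = −18.0 kJ mol⁻¹)
    substrate → target (k = 2.80 × 10⁻⁴ min⁻¹, Ea = 114 kJ mol⁻¹)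
    (constants at 70 °C)

At the end of winter, intermediate B, the resting state, holds 60.5%, more than the 10.6% in intermediate A. At the change of temperature, intermediate A stands at 11.4%, and its rate constant to target at 70 °C is 8.5 × 10⁻⁴ min⁻¹. The equivalent time 0.343 h rests on the activation energy read for substrate, so redo it with this step's 106 kJ mol⁻¹: 0.427 h at 70 °C. Multiplying the amount and the rate constant by it gives an estimate of 0.25 points, with intermediate A held at its value at the change of temperature; winter stands 0.20 points above dawn.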